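**Retrosynthetic overview**
- Locants used below: C1 = ring CH carrying C15(=C17H2)–C16(=O)O, C4 = lactone C–O carbon, C5 = CHOAc, C13 = CHOH. The 14-membered ring is closed last at C12–C13 by a new nickel-catalysed reductive ynal macrocyclization that also sets C13 and the 11E olefin.
- The ynal comes from a Negishi sp3–sp2 union (C7–C8) of an east lactone iodide with a west (Z)-iodo-enyne from but-2-yn-1-ol (8Z olefin preset).
- The 7-membered α-methylene lactone is formed first: the C16 acid opens a (4S,5S)-epoxide at C4 with inversion (gives 4R,5S). C16 comes from the isopropenyl methyl by ene chlorination and oxidation.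
- The epoxide comes from Shi epoxidation of an E olefin built by Zr-catalysed methylalumination of an alkyne made from a methyl ketone.
- C1 and eleven skeletal carbons come from (R)-limonene oxide by periodate cleavage.

Assumption: the SMILES is read as (1R,4R,5S,13R), 8Z, 11E in the locants above; (R)-limonene 1,2-oxide (cis/trans mixture) and the L-fructose-derived Shi ketone are taken as purchasable.

**Step 1**
Reactants: 1 (4R)-limonene 1,2-oxide (cis/trans mixture)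
Product: 2 (3R)-6-oxo-3-(prop-1-en-2-yl)heptanal
Conditions: H5IO6 (1.1 equiv), THF/H2O, 0 °C → rt
Reagents that add atoms: water, O
Why: Epoxide hydrolysis followed by periodate glycol cleavage (Malaprade reaction) cuts the ring between the two epoxide carbons, so both epoxide diastereomers give one keto aldehyde and the untouched limonene stereocentre becomes C1 (R).

**Step 2**
Reactants: 2 (3R)-6-oxo-3-(prop-1-en-2-yl)heptanal
Product: 3 (5R)-7-hydroxy-5-(prop-1-en-2-yl)heptan-2-one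
Conditions: NaBH4 (0.3 equiv), CH2Cl2/EtOH (7:3), −78 °C
Reagents that add atoms: none
Why: Chemoselective borohydride reduction, since the aldehyde reacts far faster than the methyl ketone at −78 °C and no stereocentre is formed.

**Step 3**
Reactants: 3 (5R)-7-hydroxy-5-(prop-1-en-2-yl)heptan-2-one
Product: 4 (5R)-7-[(tert-butyldiphenylsilyl)oxy]-5-(prop-1-en-2-yl)heptan-2-one
Conditions: TBDPSCl, imidazole, CH2Cl2, 0 °C → rt
Reagents that add atoms: tert-butyl(chloro)diphenylsilane, CC(C)(C)[Si](Cl)(c1ccccc1)c1ccccc1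
Why: Standard silyl ether protection of the primary alcohol (C13–O), robust to the base, AlMe3, oxidant and acid steps that follow.

**Step 4**
Reactants: 4 (5R)-7-[(tert-butyldiphenylsilyl)oxy]-5-(prop-1-en-2-yl)heptan-2-one
Product: 6 tert-butyldiphenyl{[(3R)-3-(prop-1-en-2-yl)hept-6-yn-1-yl]oxy}silane, via enol diethyl phosphate 5 (not isolated)
Conditions: LiN(iPr)2 (1.1 equiv), THF, −78 °C; ClP(O)(OEt)2, −78 °C → rt; then LiN(iPr)2 (2.3 equiv), −78 °C → rt; aq. NH4Cl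
Reagents that add atoms: none
Why: Kinetic deprotonation at the methyl group, O-phosphorylation and base-induced elimination of the terminal enol phosphate (Negishi ketone-to-alkyne protocol) turn the acetyl group into a terminal alkyne whose CH carbon becomes C5.

**Step 5**
Reactants: 6 tert-butyldiphenyl{[(3R)-3-(prop-1-en-2-yl)hept-6-yn-1-yl]oxy}silane
Product: 9 (3E,7R)-9-[(tert-butyldiphenylsilyl)oxy]-4-methyl-7-(prop-1-en-2-yl)non-3-en-1-ol, via alkenyldimethylalane 7 (not isolated), via lithium alkenylalanate 8 (not isolated)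
Conditions: AlMe3 (2.5 equiv), Cp2ZrCl2 (0.3 equiv), CH2Cl2, 0 °C → rt; then n-BuLi (1.1 equiv), hexane/THF, −30 °C; oxirane (5 equiv), −30 °C → rt; aq. potassium sodium tartrate
Reagents that add atoms: trimethylaluminium, C[Al](C)C; oxirane, C1CO1
Why: Zr-catalysed methylalumination (Negishi carboalumination) adds Me and Al syn with Me on the internal carbon, and the ate complex opens oxirane with retention at the alkenyl carbon, which fixes the E trisubstituted C4=C5 olefin and installs C6–C7.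

**Step 6**
Reactants: 9 (3E,7R)-9-[(tert-butyldiphenylsilyl)oxy]-4-methyl-7-(prop-1-en-2-yl)non-3-en-1-ol
Product: 10 tert-butyl{[(3R,6E)-9-chloro-6-methyl-3-(prop-1-en-2-yl)non-6-en-1-yl]oxy}diphenylsilane
Conditions: PPh3, N-chlorosuccinimide, CH2Cl2, −20 °C → rt
Reagents that add atoms: N-chlorosuccinimide, ClN1C(=O)CCC1=O
Why: Appel-type chlorination converts the C7 hydroxyl into an inert primary chloride, so it cannot open the later epoxide and survives the oxidations ahead.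

**Step 7**
Reactants: 10 tert-butyl{[(3R,6E)-9-chloro-6-methyl-3-(prop-1-en-2-yl)non-6-en-1-yl]oxy}diphenylsilane
Product: 11 tert-butyl{[(3R)-5-[(2S,3S)-3-(2-chloroethyl)-2-methyloxiran-2-yl]-3-(prop-1-en-2-yl)pentyl]oxy}diphenylsilane
Conditions: L-fructose-derived Shi ketone (0.3 equiv), KHSO5 (as 2KHSO5·KHSO4·K2SO4, 1.5 equiv), K2CO3, Bu4NHSO4 (cat.), MeCN/CH2(OMe)2/aq. Na2B4O7 buffer (pH 10.5), 0 °C
Reagents that add atoms: potassium peroxymonosulfate, [K+].[O-]S(=O)(=O)OO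
Why: Shi asymmetric epoxidation, in which the chiral dioxirane epoxidises the electron-rich E trisubstituted olefin in preference to the 1,1-disubstituted isopropenyl group and, under catalyst control, gives the (4S,5S)-epoxide (the D-fructose ketone gives 4R,5R).

**Step 8**
Reactants: 11 tert-butyl{[(3R)-5-[(2S,3S)-3-(2-chloroethyl)-2-methyloxiran-2-yl]-3-(prop-1-en-2-yl)pentyl]oxy}diphenylsilane
Product: 12 tert-butyl{[(3R)-5-[(2S,3S)-3-(2-chloroethyl)-2-methyloxiran-2-yl]-3-(3-chloroprop-1-en-2-yl)pentyl]oxy}diphenylsilane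
Conditions: Ca(OCl)2, solid CO2, CH2Cl2/H2O, 0 °C
Reagents that add atoms: calcium hypochlorite, [Ca+2].[O-]Cl.[O-]Cl
Why: Ene-type allylic chlorination by HOCl puts Cl on the terminal CH2 and removes a methyl proton, as with other isopropenyl terpenoids, so the isopropenyl group becomes a 2-substituted allyl chloride while the C1–H stereocentre and the epoxide stay intact at near-neutral pH.

**Step 9**
Reactants: 12 tert-butyl{[(3R)-5-[(2S,3S)-3-(2-chloroethyl)-2-methyloxiran-2-yl]-3-(3-chloroprop-1-en-2-yl)pentyl]oxy}diphenylsilane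
Product: 13 (3R)-5-[(tert-butyldiphenylsilyl)oxy]-3-{2-[(2S,3S)-3-(2-chloroethyl)-2-methyloxiran-2-yl]ethyl}-2-methylidenepentanal
Conditions: N-methylmorpholine N-oxide (4 equiv), 4 Å MS, MeCN, 40 °C
Reagents that add atoms: N-methylmorpholine N-oxide, C[N+]1([O-])CCOCC1
Why: Amine N-oxide oxidation of the activated allylic chloride (Ganem variant of the Kornblum oxidation) gives the 2-substituted acrolein (C16 aldehyde), while the unactivated primary chloride and the epoxide do not react.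

**Step 10**
Reactants: 13 (3R)-5-[(tert-butyldiphenylsilyl)oxy]-3-{2-[(2S,3S)-3-(2-chloroethyl)-2-methyloxiran-2-yl]ethyl}-2-methylidenepentanal
Product: 15 (4R,7R)-4-{2-[(tert-butyldiphenylsilyl)oxy]ethyl}-7-[(1S)-3-chloro-1-hydroxypropyl]-7-methyl-3-methylideneoxepan-2-one, via epoxy acid 14 (not isolated)
Conditions: NaClO2, NaH2PO4, 2-methyl-2-butene, t-BuOH/H2O, 0 °C; extract; then CSA (10 mol%), CH2Cl2, 0 °C → rt
Reagents that add atoms: sodium chlorite, [Na+].[O-]Cl=O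
Why: Pinnick oxidation gives the acrylic acid, whose carboxyl then opens the protonated epoxide 7-exo at the tertiary carbon with inversion (acid-catalysed epoxy-acid lactonization), turning 4S into 4R and leaving the C5–O bond untouched (5S).

**Step 11**
Reactants: 15 (4R,7R)-4-{2-[(tert-butyldiphenylsilyl)oxy]ethyl}-7-[(1S)-3-chloro-1-hydroxypropyl]-7-methyl-3-methylideneoxepan-2-one
Product: 16 (1S)-1-[(2R,5R)-5-{2-[(tert-butyldiphenylsilyl)oxy]ethyl}-2-methyl-6-methylidene-7-oxooxepan-2-yl]-3-chloropropyl acetate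
Conditions: Ac2O, pyridine, DMAP (cat.), CH2Cl2, rt
Reagents that add atoms: acetic anhydride, CC(=O)OC(C)=O
Why: DMAP-catalysed acetylation of the only free hydroxyl installs the C5 acetate of the target with retention.

**Step 12**
Reactants: 16 (1S)-1-[(2R,5R)-5-{2-[(tert-butyldiphenylsilyl)oxy]ethyl}-2-methyl-6-methylidene-7-oxooxepan-2-yl]-3-chloropropyl acetate
Product: 17 (1S)-1-[(2R,5R)-5-{2-[(tert-butyldiphenylsilyl)oxy]ethyl}-2-methyl-6-methylidene-7-oxooxepan-2-yl]-3-iodopropyl acetate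
Conditions: NaI (5 equiv), 2-butanone, 75 °C
Reagents that add atoms: sodium iodide, [Na+].[I-]
Why: Finkelstein halide exchange at the unhindered primary carbon gives the iodide needed for zinc insertion.

**Step 13**
Reactants: 18 but-2-yn-1-ol
Product: 20 (2Z)-3-iodobut-2-en-1-ol, via cyclic alkenylaluminate 19 (not isolated)
Conditions: NaAlH2(OCH2CH2OMe)2 (1.5 equiv), THF, 0 °C → rt; then I2, THF, −78 °C → 0 °C
Reagents that add atoms: iodine, II
Why: Hydroxyl-directed anti-hydroalumination of the propargylic alcohol places Al on C3, and iodinolysis with retention gives the Z vinyl iodide that presets the 8Z olefin.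

**Step 14**
Reactants: 20 (2Z)-3-iodobut-2-en-1-ol
Product: 21 (2Z)-1-bromo-3-iodobut-2-ene
Conditions: CBr4, PPh3, CH2Cl2, 0 °C
Reagents that add atoms: carbon tetrabromide, BrC(Br)(Br)Br
Why: Appel bromination of the primary allylic alcohol proceeds without touching the vinyl iodide or the olefin geometry.

**Step 15**
Reactants: 21 (2Z)-1-bromo-3-iodobut-2-ene
Product: 22 (5Z)-6-iodohept-5-en-2-yne
Conditions: 1-propynylmagnesium bromide (1.3 equiv), CuI (10 mol%), THF, 0 °C → rt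
Reagents that add atoms: 1-propynylmagnesium bromide, CC#C[Mg]Br
Why: Copper-catalysed SN2 allyl–alkynyl coupling at the primary allylic bromide gives the skipped enyne (C8–C12 and both methyls) and leaves the less reactive vinyl iodide in place.

**Step 16**
Reactants: 17 (1S)-1-[(2R,5R)-5-{2-[(tert-butyldiphenylsilyl)oxy]ethyl}-2-methyl-6-methylidene-7-oxooxepan-2-yl]-3-iodopropyl acetate; 22 (5Z)-6-iodohept-5-en-2-yne
Product: 24 (1S,4Z)-1-[(2R,5R)-5-{2-[(tert-butyldiphenylsilyl)oxy]ethyl}-2-methyl-6-methylidene-7-oxooxepan-2-yl]-4-methylnon-4-en-7-yn-1-yl acetate, via alkylzinc iodide 23 (not isolated)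
Conditions: 17, Zn dust (3 equiv), LiCl, THF, 35 °C; then 22 (1.2 equiv), PdCl2(dppf) (5 mol%), THF, rt → 45 °C
Reagents that add atoms: none
Why: Negishi sp3–sp2 cross-coupling, in which the ester-tolerant alkylzinc iodide couples with the vinyl iodide with retention of geometry to forge C7–C8 and deliver the 8Z olefin.

**Step 17**
Reactants: 24 (1S,4Z)-1-[(2R,5R)-5-{2-[(tert-butyldiphenylsilyl)oxy]ethyl}-2-methyl-6-methylidene-7-oxooxepan-2-yl]-4-methylnon-4-en-7-yn-1-yl acetate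
Product: 25 (1S,4Z)-1-[(2R,5R)-5-(2-hydroxyethyl)-2-methyl-6-methylidene-7-oxooxepan-2-yl]-4-methylnon-4-en-7-yn-1-yl acetate
Conditions: HF·pyridine, THF/pyridine, 0 °C → rt
Reagents that add atoms: none
Why: Buffered fluoride desilylation frees the C13 alcohol without acyl migration or Michael addition to the α-methylene lactone.

**Step 18**
Reactants: 25 (1S,4Z)-1-[(2R,5R)-5-(2-hydroxyethyl)-2-methyl-6-methylidene-7-oxooxepan-2-yl]-4-methylnon-4-en-7-yn-1-yl acetate
Product: 26 (1S,4Z)-4-methyl-1-[(2R,5R)-2-methyl-6-methylidene-7-oxo-5-(2-oxoethyl)oxepan-2-yl]non-4-en-7-yn-1-yl acetate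
Conditions: PhI(OAc)2 (1.2 equiv), TEMPO (10 mol%), CH2Cl2, rt
Reagents that add atoms: none
Why: TEMPO-catalysed oxidation with PhI(OAc)2 converts the primary alcohol into the C13 aldehyde under neutral conditions that spare the skipped enyne and the lactone.

**Step 19**
Reactants: 26 (1S,4Z)-4-methyl-1-[(2R,5R)-2-methyl-6-methylidene-7-oxo-5-(2-oxoethyl)oxepan-2-yl]non-4-en-7-yn-1-yl acetate
Product: 28 (1R,3R,4E,7Z,11S,12R)-3-hydroxy-4,8,12-trimethyl-15-methylidene-14-oxo-13-oxabicyclo[10.3.2]heptadeca-4,7-dien-11-yl acetate, via triethylsilyl ether 27 (not isolated)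
Conditions: Ni(cod)2 (20 mol%), (4S,5S)-1,3-bis(2-cyclohexylphenyl)-4,5-diphenylimidazolinium BF4 (22 mol%), KOt-Bu (22 mol%), Et3SiH (4 equiv), THF, rt, 26 added over 12 h (final 2 mM); then AcOH/THF/H2O (3:1:1), rt
Reagents that add atoms: none
Why: Proposed new method: zerovalent nickel bound to a C2-symmetric N-heterocyclic carbene should join the aldehyde and the alkyne of 26 by oxidative cyclisation to an oxanickelacyclopentene with the C–C bond at the methyl-bearing alkyne carbon (small-substituent steric rule, 14-membered endo closure), after which σ-bond metathesis with Et3SiH and C–H reductive elimination deliver H syn to the new bond (hence 11E) and the chiral carbene dictates the aldehyde face (13R, the ligand antipode being chosen by screening), while the aprotic silane conditions should leave the α-methylene lactone alone; the closest known reaction type is the nickel-catalysed reductive aldehyde–alkyne coupling and its macrocyclic ynal variant with achiral ligands, which has not been shown with a chiral carbene on a methyl-capped skipped enynal to close a 14-membered carbocycle.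

**Compound list**
1 | (4R)-limonene 1,2-oxide, (4R)-1-methyl-4-(prop-1-en-2-yl)-7-oxabicyclo[4.1.0]heptane (cis/trans mixture) | CC(=C)[C@@H]1CCC2(C)OC2C1 | starting material
2 | (3R)-6-oxo-3-(prop-1-en-2-yl)heptanal | CC(=O)CC[C@H](CC=O)C(C)=C | intermediate
3 | (5R)-7-hydroxy-5-(prop-1-en-2-yl)heptan-2-one | CC(=O)CC[C@H](CCO)C(C)=C | intermediate
4 | (5R)-7-[(tert-butyldiphenylsilyl)oxy]-5-(prop-1-en-2-yl)heptan-2-one | CC(=O)CC[C@H](CCO[Si](c1ccccc1)(c1ccccc1)C(C)(C)C)C(C)=C | intermediate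
5 | diethyl (5R)-7-[(tert-butyldiphenylsilyl)oxy]-5-(prop-1-en-2-yl)hept-1-en-2-yl phosphate | C=C(OP(=O)(OCC)OCC)CC[C@H](CCO[Si](c1ccccc1)(c1ccccc1)C(C)(C)C)C(C)=C | intermediate
6 | tert-butyldiphenyl{[(3R)-3-(prop-1-en-2-yl)hept-6-yn-1-yl]oxy}silane | C#CCC[C@H](CCO[Si](c1ccccc1)(c1ccccc1)C(C)(C)C)C(C)=C | intermediate
7 | dimethyl[(1E,5R)-7-[(tert-butyldiphenylsilyl)oxy]-2-methyl-5-(prop-1-en-2-yl)hept-1-en-1-yl]alumane | C[Al](C)/C=C(\C)CC[C@H](CCO[Si](c1ccccc1)(c1ccccc1)C(C)(C)C)C(C)=C | intermediate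
8 | lithium butyl(dimethyl)[(1E,5R)-7-[(tert-butyldiphenylsilyl)oxy]-2-methyl-5-(prop-1-en-2-yl)hept-1-en-1-yl]aluminate | [Li+].CCCC[Al-](C)(C)/C=C(\C)CC[C@H](CCO[Si](c1ccccc1)(c1ccccc1)C(C)(C)C)C(C)=C | intermediate
9 | (3E,7R)-9-[(tert-butyldiphenylsilyl)oxy]-4-methyl-7-(prop-1-en-2-yl)non-3-en-1-ol | OCC/C=C(\C)CC[C@H](CCO[Si](c1ccccc1)(c1ccccc1)C(C)(C)C)C(C)=C | intermediate
10 | tert-butyl{[(3R,6E)-9-chloro-6-methyl-3-(prop-1-en-2-yl)non-6-en-1-yl]oxy}diphenylsilane | ClCC/C=C(\C)CC[C@H](CCO[Si](c1ccccc1)(c1ccccc1)C(C)(C)C)C(C)=C | intermediate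
11 | tert-butyl{[(3R)-5-[(2S,3S)-3-(2-chloroethyl)-2-methyloxiran-2-yl]-3-(prop-1-en-2-yl)pentyl]oxy}diphenylsilane | ClCC[C@@H]1O[C@@]1(C)CC[C@H](CCO[Si](c2ccccc2)(c2ccccc2)C(C)(C)C)C(C)=C | intermediate
12 | tert-butyl{[(3R)-5-[(2S,3S)-3-(2-chloroethyl)-2-methyloxiran-2-yl]-3-(3-chloroprop-1-en-2-yl)pentyl]oxy}diphenylsilane | ClCC[C@@H]1O[C@@]1(C)CC[C@H](CCO[Si](c2ccccc2)(c2ccccc2)C(C)(C)C)C(=C)CCl | intermediate
13 | (3R)-5-[(tert-butyldiphenylsilyl)oxy]-3-{2-[(2S,3S)-3-(2-chloroethyl)-2-methyloxiran-2-yl]ethyl}-2-methylidenepentanal | ClCC[C@@H]1O[C@@]1(C)CC[C@H](CCO[Si](c2ccccc2)(c2ccccc2)C(C)(C)C)C(=C)C=O | intermediate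
14 | (3R)-5-[(tert-butyldiphenylsilyl)oxy]-3-{2-[(2S,3S)-3-(2-chloroethyl)-2-methyloxiran-2-yl]ethyl}-2-methylidenepentanoic acid | ClCC[C@@H]1O[C@@]1(C)CC[C@H](CCO[Si](c2ccccc2)(c2ccccc2)C(C)(C)C)C(=C)C(=O)O | intermediate
15 | (4R,7R)-4-{2-[(tert-butyldiphenylsilyl)oxy]ethyl}-7-[(1S)-3-chloro-1-hydroxypropyl]-7-methyl-3-methylideneoxepan-2-one | C=C1C(=O)O[C@@](C)([C@@H](O)CCCl)CC[C@@H]1CCO[Si](c2ccccc2)(c2ccccc2)C(C)(C)C | intermediate
16 | (1S)-1-[(2R,5R)-5-{2-[(tert-butyldiphenylsilyl)oxy]ethyl}-2-methyl-6-methylidene-7-oxooxepan-2-yl]-3-chloropropyl acetate | C=C1C(=O)O[C@@](C)([C@@H](OC(C)=O)CCCl)CC[C@@H]1CCO[Si](c2ccccc2)(c2ccccc2)C(C)(C)C | intermediate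
17 | (1S)-1-[(2R,5R)-5-{2-[(tert-butyldiphenylsilyl)oxy]ethyl}-2-methyl-6-methylidene-7-oxooxepan-2-yl]-3-iodopropyl acetate | C=C1C(=O)O[C@@](C)([C@@H](OC(C)=O)CCI)CC[C@@H]1CCO[Si](c2ccccc2)(c2ccccc2)C(C)(C)C | intermediate
18 | but-2-yn-1-ol | CC#CCO | starting material
19 | sodium 2,2-bis(2-methoxyethoxy)-3-methyl-2,5-dihydro-1,2-oxaluminol-2-uide (cyclic alkenylaluminate) | [Na+].CC1=CCO[Al-]1(OCCOC)OCCOC | intermediate
20 | (2Z)-3-iodobut-2-en-1-ol | C/C(I)=C/CO | intermediate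
21 | (2Z)-1-bromo-3-iodobut-2-ene | C/C(I)=C/CBr | intermediate
22 | (5Z)-6-iodohept-5-en-2-yne | C/C(I)=C/CC#CC | intermediate
23 | {(3S)-3-(acetyloxy)-3-[(2R,5R)-5-{2-[(tert-butyldiphenylsilyl)oxy]ethyl}-2-methyl-6-methylidene-7-oxooxepan-2-yl]propyl}(iodo)zinc | C=C1C(=O)O[C@@](C)([C@@H](OC(C)=O)CC[Zn]I)CC[C@@H]1CCO[Si](c2ccccc2)(c2ccccc2)C(C)(C)C | intermediate
24 | (1S,4Z)-1-[(2R,5R)-5-{2-[(tert-butyldiphenylsilyl)oxy]ethyl}-2-methyl-6-methylidene-7-oxooxepan-2-yl]-4-methylnon-4-en-7-yn-1-yl acetate | C=C1C(=O)O[C@@](C)([C@@H](OC(C)=O)CC/C(C)=C\CC#CC)CC[C@@H]1CCO[Si](c2ccccc2)(c2ccccc2)C(C)(C)C | intermediate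
25 | (1S,4Z)-1-[(2R,5R)-5-(2-hydroxyethyl)-2-methyl-6-methylidene-7-oxooxepan-2-yl]-4-methylnon-4-en-7-yn-1-yl acetate | C=C1C(=O)O[C@@](C)([C@@H](OC(C)=O)CC/C(C)=C\CC#CC)CC[C@@H]1CCO | intermediate
26 | (1S,4Z)-4-methyl-1-[(2R,5R)-2-methyl-6-methylidene-7-oxo-5-(2-oxoethyl)oxepan-2-yl]non-4-en-7-yn-1-yl acetate | C=C1C(=O)O[C@@](C)([C@@H](OC(C)=O)CC/C(C)=C\CC#CC)CC[C@@H]1CC=O | intermediate
27 | (1R,3R,4E,7Z,11S,12R)-4,8,12-trimethyl-15-methylidene-14-oxo-3-[(triethylsilyl)oxy]-13-oxabicyclo[10.3.2]heptadeca-4,7-dien-11-yl acetate | C=C1C(=O)O[C@]2(C)CC[C@@H]1C[C@@H](O[Si](CC)(CC)CC)/C(C)=C/C/C=C(/C)CC[C@@H]2OC(C)=O | intermediate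
28 | (1R,3R,4E,7Z,11S,12R)-3-hydroxy-4,8,12-trimethyl-15-methylidene-14-oxo-13-oxabicyclo[10.3.2]heptadeca-4,7-dien-11-yl acetate (CNP0130972.5) | C=C1C(=O)O[C@]2(C)CC[C@@H]1C[C@@H](O)/C(C)=C/C/C=C(/C)CC[C@@H]2OC(C)=O | target

**Totals**
Total step count: 19. Longest linear sequence: 16 steps (steps 1–12 and 16–19); steps 13–15 make the west fragment.

**Three steps most likely to fail**

Step 19 (the proposed new macrocyclization). The risks are competing aldehyde hydrosilylation, engagement of the α-methylene lactone by nickel, the wrong alkyne regiochemistry and a poor 13R:13S ratio. The fallback uses known chemistry; it sets out from 22 and 17 and comes back at 28. Hydrozirconation of 22 with excess Cp2Zr(H)Cl (THF, 50 °C, zirconium ending on the methyl-bearing carbon) and NBS gives (2E,5Z)-2-bromo-6-iodohepta-2,5-diene F1. The zinc reagent 23 made from 17 couples with F1 at the C–I bond only (PdCl2(dppf), rt) to give (1S,4Z,7E)-8-bromo-1-[(2R,5R)-5-{2-[(tert-butyldiphenylsilyl)oxy]ethyl}-2-methyl-6-methylidene-7-oxooxepan-2-yl]-4-methylnona-4,7-dien-1-yl acetate F2. HF·pyridine gives (1S,4Z,7E)-8-bromo-1-[(2R,5R)-5-(2-hydroxyethyl)-2-methyl-6-methylidene-7-oxooxepan-2-yl]-4-methylnona-4,7-dien-1-yl acetate F3, and PhI(OAc)2/TEMPO gives (1S,4Z,7E)-8-bromo-4-methyl-1-[(2R,5R)-2-methyl-6-methylidene-7-oxo-5-(2-oxoethyl)oxepan-2-yl]nona-4,7-dien-1-yl acetate F4. An intramolecular Nozaki–Hiyama–Kishi reaction (CrCl2 excess, NiCl2 cat., DMSO/THF, high dilution) then closes the ring to 28. If the 13-epimer prevails, the mixture is oxidised with Dess–Martin periodinane to (1R,4E,7Z,11S,12R)-4,8,12-trimethyl-15-methylidene-3,14-dioxo-13-oxabicyclo[10.3.2]heptadeca-4,7-dien-11-yl acetate F5 and reduced with (S)-Me-CBS/catecholborane to 28.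

Step 10 (7-exo epoxy-acid lactonization at a tertiary carbon). The risks are 8-endo attack, epoxide hydrolysis or rearrangement, and a sluggish carboxyl nucleophile. The fallback sets out from 12 and comes back at 16, using the more nucleophilic alcohol and oxidising afterwards. CsOAc in DMF displaces the allylic chloride to give 2-[(3R)-1-[(tert-butyldiphenylsilyl)oxy]-5-[(2S,3S)-3-(2-chloroethyl)-2-methyloxiran-2-yl]pentan-3-yl]prop-2-en-1-yl acetate F6. K2CO3/MeOH gives 2-[(3R)-1-[(tert-butyldiphenylsilyl)oxy]-5-[(2S,3S)-3-(2-chloroethyl)-2-methyloxiran-2-yl]pentan-3-yl]prop-2-en-1-ol F7. CSA (cat.) in CH2Cl2 effects 7-exo epoxide opening by the hydroxyl with inversion at C4 to give (1S)-1-[(2R,5R)-5-{2-[(tert-butyldiphenylsilyl)oxy]ethyl}-2-methyl-6-methylideneoxepan-2-yl]-3-chloropropan-1-ol F8. Ac2O/pyridine/DMAP gives (1S)-1-[(2R,5R)-5-{2-[(tert-butyldiphenylsilyl)oxy]ethyl}-2-methyl-6-methylideneoxepan-2-yl]-3-chloropropyl acetate F9. Allylic oxidation of the ring O–CH2 with CrO3·3,5-dimethylpyrazole (CH2Cl2, −20 °C) then gives the α-methylene lactone 16.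

Step 8 (ene chlorination beside an acid-sensitive epoxide). The risks are epoxide opening and proton loss from C1–H instead of the methyl group. The fallback sets out from 9 and comes back at 13, oxidising the methyl group by carbanion chemistry before the epoxide exists. Metalation of the isopropenyl methyl (n-BuLi 2.5 equiv, TMEDA, hexane, rt), borylation with B(OMe)3 and oxidation with H2O2/NaOH give (3E,7R)-9-[(tert-butyldiphenylsilyl)oxy]-7-(3-hydroxyprop-1-en-2-yl)-4-methylnon-3-en-1-ol F10. MnO2 oxidises only the allylic alcohol to (3R,6E)-3-{2-[(tert-butyldiphenylsilyl)oxy]ethyl}-9-hydroxy-6-methyl-2-methylidenenon-6-enal F11. PPh3/N-chlorosuccinimide gives (3R,6E)-3-{2-[(tert-butyldiphenylsilyl)oxy]ethyl}-9-chloro-6-methyl-2-methylidenenon-6-enal F12. Shi epoxidation with the L-fructose-derived ketone, as in step 7, then gives 13.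

**Further compounds**
F1 | step 19 | (2E,5Z)-2-bromo-6-iodohepta-2,5-diene | C/C(I)=C/C/C=C(\C)Br
F2 | step 19 | (1S,4Z,7E)-8-bromo-1-[(2R,5R)-5-{2-[(tert-butyldiphenylsilyl)oxy]ethyl}-2-methyl-6-methylidene-7-oxooxepan-2-yl]-4-methylnona-4,7-dien-1-yl acetate | C=C1C(=O)O[C@@](C)([C@@H](OC(C)=O)CC/C(C)=C\C/C=C(\C)Br)CC[C@@H]1CCO[Si](c2ccccc2)(c2ccccc2)C(C)(C)C
F3 | step 19 | (1S,4Z,7E)-8-bromo-1-[(2R,5R)-5-(2-hydroxyethyl)-2-methyl-6-methylidene-7-oxooxepan-2-yl]-4-methylnona-4,7-dien-1-yl acetate | C=C1C(=O)O[C@@](C)([C@@H](OC(C)=O)CC/C(C)=C\C/C=C(\C)Br)CC[C@@H]1CCO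
F4 | step 19 | (1S,4Z,7E)-8-bromo-4-methyl-1-[(2R,5R)-2-methyl-6-methylidene-7-oxo-5-(2-oxoethyl)oxepan-2-yl]nona-4,7-dien-1-yl acetate | C=C1C(=O)O[C@@](C)([C@@H](OC(C)=O)CC/C(C)=C\C/C=C(\C)Br)CC[C@@H]1CC=O
F5 | step 19 | (1R,4E,7Z,11S,12R)-4,8,12-trimethyl-15-methylidene-3,14-dioxo-13-oxabicyclo[10.3.2]heptadeca-4,7-dien-11-yl acetate | C=C1C(=O)O[C@]2(C)CC[C@@H]1CC(=O)/C(C)=C/C/C=C(/C)CC[C@@H]2OC(C)=O
F6 | step 10 | 2-[(3R)-1-[(tert-butyldiphenylsilyl)oxy]-5-[(2S,3S)-3-(2-chloroethyl)-2-methyloxiran-2-yl]pentan-3-yl]prop-2-en-1-yl acetate | ClCC[C@@H]1O[C@@]1(C)CC[C@H](CCO[Si](c2ccccc2)(c2ccccc2)C(C)(C)C)C(=C)COC(C)=O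
F7 | step 10 | 2-[(3R)-1-[(tert-butyldiphenylsilyl)oxy]-5-[(2S,3S)-3-(2-chloroethyl)-2-methyloxiran-2-yl]pentan-3-yl]prop-2-en-1-ol | ClCC[C@@H]1O[C@@]1(C)CC[C@H](CCO[Si](c2ccccc2)(c2ccccc2)C(C)(C)C)C(=C)CO
F8 | step 10 | (1S)-1-[(2R,5R)-5-{2-[(tert-butyldiphenylsilyl)oxy]ethyl}-2-methyl-6-methylideneoxepan-2-yl]-3-chloropropan-1-ol | C=C1CO[C@@](C)([C@@H](O)CCCl)CC[C@@H]1CCO[Si](c2ccccc2)(c2ccccc2)C(C)(C)C
F9 | step 10 | (1S)-1-[(2R,5R)-5-{2-[(tert-butyldiphenylsilyl)oxy]ethyl}-2-methyl-6-methylideneoxepan-2-yl]-3-chloropropyl acetate | C=C1CO[C@@](C)([C@@H](OC(C)=O)CCCl)CC[C@@H]1CCO[Si](c2ccccc2)(c2ccccc2)C(C)(C)C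
F10 | step 8 | (3E,7R)-9-[(tert-butyldiphenylsilyl)oxy]-7-(3-hydroxyprop-1-en-2-yl)-4-methylnon-3-en-1-ol | OCC/C=C(\C)CC[C@H](CCO[Si](c1ccccc1)(c1ccccc1)C(C)(C)C)C(=C)CO
F11 | step 8 | (3R,6E)-3-{2-[(tert-butyldiphenylsilyl)oxy]ethyl}-9-hydroxy-6-methyl-2-methylidenenon-6-enal | OCC/C=C(\C)CC[C@H](CCO[Si](c1ccccc1)(c1ccccc1)C(C)(C)C)C(=C)C=O
F12 | step 8 | (3R,6E)-3-{2-[(tert-butyldiphenylsilyl)oxy]ethyl}-9-chloro-6-methyl-2-methylidenenon-6-enal | ClCC/C=C(\C)CC[C@H](CCO[Si](c1ccccc1)(c1ccccc1)C(C)(C)C)C(=C)C=O
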